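# Total synthesis proposal: the target (14)

Flavone numbering is used for the target (O1, C2, C3, C4, C4a, C5–C8, C8a; ring B C1'–C6'; side chain C1''–C3''). Coumarin numbering is used only where stated.

## The problem

1. The target (14) is a 3-O-methylflavonol. Its ring A (C4a, C5–C8, C8a) is a phloroglucinol with six different positions: O1 on C8a, OH on C5 and C7, the carbonyl carbon C4 on C4a, H on C8, and the 3-hydroxy-3-methylbutyl chain on C6.
2. There is no stereocentre, so the problem is one of position and chemoselectivity only.
3. C6 and C8 each lie between two oxygen-bearing carbons and differ little in nucleophilicity. Every late C–C bond formation on a 5,7-dihydroxyflavone therefore has to win a C6/C8 (and C/O) contest.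
4. The classical ring-C closures only move this problem. A C-alkylated 2,4,6-trihydroxyphenyl ketone has two ortho hydroxyls, and closure through one or the other gives the 6- or the 8-substituted flavone.
5. Of the five oxygen substituents only O3 is methylated, and it is neither the most acidic nor the most accessible one.
6. The tertiary alcohol sits three carbons from ring A between two free phenols. Acid turns it into a 2,2-dimethylchroman or an alkene, so it must appear late and under non-acidic conditions.
7. Enabling feature one: C8a–O1 is para to C6. Once the C4–C4a bond is cut, ring A with its chain has a local mirror plane through C6 and C8a, which makes C4a and C8 (and O5 and O7) equivalent and leaves O1 as the one unique oxygen.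
8. Enabling feature two: C3''(OH)Me2 together with the flanking O5 (or O7) is the retron of a six-membered aryl lactone (C6–C1''–C2''–C3''(=O)–O–C5). This lactone is acid-proof, and its opening restores the mirror plane.

## Retrosynthesis

**14 ⇒ 12 (through 13).**
- Cut: the two C3''–CH3 bonds. C3'' is joined to O5 as a dihydrocoumarin-type lactone.
- The neighbouring cuts (C6–C1'', or hydration of a prenyl alkene) leave the acid-sensitive alcohol to be made next to free phenols under cationic or radical conditions.
- Here the alcohol and the 5-OH appear together, in the last step, in basic medium.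
- 12 has no labile group and allows strong acid earlier in the route.
- The forward reaction must take the aryl ester and spare C4=O. Prior formation of the 7- and 4'-phenoxides, both conjugated with C4=O, should secure this.

**12 ⇒ 11.**
- No skeletal bond is cut. A C1''=C2'' double bond is added, so the lactone becomes a coumarin.
- The coumarin is available in one step from a C3-symmetric arene and resists base better than the saturated aryl lactone.
- Its conjugation also makes the hydroxyl para to the chain the most acidic one, which the O1–C2 cut below exploits.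
- The forward step must reduce a cis-disubstituted lactone alkene beside the tetrasubstituted C2=C3 bond of the γ-pyrone.

**11 ⇒ 9 (through 10). Key disconnection.**
- Cut: C4–C4a.
- Cutting O1–C2 or C2–C3 instead keeps the acyl carbon on ring A between two candidate hydroxyls and brings back the 6/8 ambiguity.
- Cutting C4–C4a keeps O1 attached and leaves two ortho carbons. Either of them leads to 14, because the lactone that distinguishes them is deleted at the end.
- A tetracycle becomes a coumarin aryl vinyl ether with one rotatable link.
- The forward reaction is an intramolecular acylation by an ester that already carries the 3-OMe. The 4'-O-tert-butyl group is chosen so that it leaves in the same acid.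

**9 ⇒ 3 + 8.**
- Cut: O1–C2.
- This is the only regiochemical decision of the route, namely which oxygen of 3 becomes O1.
- The required oxygen (coumarin 7-OH) is para to the chain-bearing carbon. It is therefore the more acidic hydroxyl and the one without a peri neighbour.
- Both fragments are small. The forward reaction is a vinylic substitution on a β-bromoacrylate.

**3 ⇒ 1 + 2.**
- Cut: C6–C1'' and O5–C3''.
- All positions of 1 are equivalent, so the chain carbon and its flanking oxygen are set without any selectivity.

**8 ⇒ 6 (through 7) ⇒ 4 + 5.**
- Cut: C2–Br, then C2=C3.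
- The C3 unit carries the methoxy group from the start, so O3 never has to be told apart from a phenol.

## Roads not taken

**Alternative 1 (the obvious route):**
- Cut: C6–C1'', with the alcohol derived from a prenyl group.
- Forward: C-prenylation, or O-prenylation followed by a sigmatropic or 1,3-shift, of the flavonol 3-methyl ether A1 to the 6-prenyl compound A2. Markovnikov hydration of the alkene follows.
- A1 itself needs a synthesis or a selective 3-O-methylation.
- The prenyl transfer must discriminate C6, C8 and three phenolic oxygens. A shift from O5 can run on to C8, and one from O7 reaches both carbons. The 7- and 4'-hydroxyls therefore have to be protected and released.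
- The hydration creates a cationic or radical centre at C3'' between two ortho phenols, where chroman closure competes.
- The chosen plan needs no C6/C8 selectivity and no phenol protection on ring A.

**Alternative 2:**
- Cut: the same C6–C1'' bond, formed by cross-coupling.
- Forward: regioselective iodination to the 6-iodide A3, Heck coupling with the commercial tertiary allylic C5 alcohol to A4, then hydrogenation with debenzylation.
- The positional problem is only moved to the iodination, whose C6/C8 outcome depends on the protection pattern of O5 and O7.
- Several protecting-group steps are added.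
- A4 is a tertiary allylic alcohol ortho to a free 5-OH and ionises easily towards a chromene.
- The 3-OMe question remains unsolved.

**Alternative 3:**
- Cut: O1–C2 and C2–C3, the classical Allan–Robinson or Baker–Venkataraman logic.
- Forward: aroylation and cyclodehydration of the C-alkylated ω-methoxyketone A5.
- The ketone is flanked by two free hydroxyls, and closure through the one next to the chain gives the 8-isomer A6 beside 14.
- The tertiary alcohol of A5 would not survive the acidic acylation that makes A5, nor the acid cyclodehydration.
- The chosen plan starts from the same symmetric ring but cuts the one bond that turns the symmetry into an advantage.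

Key step: step 5

Remark: 14 is achiral, with no stereocentre and no stereogenic double bond, so the demand for a single enantiomer is met by constitution alone. The alkene geometry of 6, 8, 9 and 10 is erased in step 5 and is not controlled.

## Route

Step 1
Reactants: 1 phloroglucinol (benzene-1,3,5-triol); 2 ethyl propiolate
Product: 3 5,7-dihydroxycoumarin (5,7-dihydroxy-2H-chromen-2-one)
Conditions: ZnCl2 (1 equiv), dioxane, 100 °C
Reagents that add atoms: none
Why: Pechmann-type condensation with a propiolate, that is Lewis-acid hydroarylation of the alkynoate followed by lactonisation; all ring positions of 1 are equivalent, so only one coumarin can form.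

Step 2
Reactants: 4 4-(tert-butoxy)benzaldehyde; 5 methyl 2-(dimethoxyphosphoryl)-2-methoxyacetate
Product: 6 methyl 3-[4-(tert-butoxy)phenyl]-2-methoxyprop-2-enoate (E/Z mixture)
Conditions: NaH (1.1 equiv), THF, 0 °C to rt
Reagents that add atoms: none
Why: Horner–Wadsworth–Emmons olefination with an α-alkoxyphosphonoacetate, a standard entry to α-alkoxycinnamates; the geometry is irrelevant because steps 3 to 5 erase it, and the future 3-OMe is built in here.

Step 3
Reactants: 6 methyl 3-[4-(tert-butoxy)phenyl]-2-methoxyprop-2-enoate
Product: 8 methyl 3-bromo-3-[4-(tert-butoxy)phenyl]-2-methoxyprop-2-enoate (E/Z mixture), via vicinal dibromide 7 (not isolated)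
Conditions: Br2 (1.05 equiv), CH2Cl2, −20 °C; then Et3N (2.5 equiv), −20 °C to rt
Reagents that add atoms: bromine, BrBr
Why: Bromination–dehydrobromination of a captodative alkene, as practised on α-alkoxyacrylates and dehydroamino esters; the α-carbon of 7 bears no hydrogen, so HBr can leave only as β-C–H plus α-C–Br, which places the bromine on the aryl-bearing carbon.

Step 4
Reactants: 3 5,7-dihydroxycoumarin; 8 methyl 3-bromo-3-[4-(tert-butoxy)phenyl]-2-methoxyprop-2-enoate
Product: 9 methyl 3-[4-(tert-butoxy)phenyl]-3-[(5-hydroxy-2-oxo-2H-chromen-7-yl)oxy]-2-methoxyprop-2-enoate (E/Z mixture)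
Conditions: Cs2CO3 (1.05 equiv), 3 (1.2 equiv), DMF, 70 °C
Reagents that add atoms: none
Why: Vinylic substitution by addition–elimination of a phenoxide on a β-haloacrylate, the first half of the Ruhemann chromone synthesis. One equivalent of base ionises the coumarin 7-OH, which is the more acidic hydroxyl (p-quinoid delocalisation into the lactone carbonyl) and lacks the peri C4–H contact of the 5-OH; the bulky tetrasubstituted electrophile should reinforce this choice.

Step 5
Reactants: 9 methyl 3-[4-(tert-butoxy)phenyl]-3-[(5-hydroxy-2-oxo-2H-chromen-7-yl)oxy]-2-methoxyprop-2-enoate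
Product: 11 5-hydroxy-8-(4-hydroxyphenyl)-9-methoxy-2H,10H-pyrano[2,3-f]chromene-2,10-dione (flavone with a coumarin lactone fused across C5–O and C6), via free phenol 10 (not isolated)
Conditions: Eaton's reagent (P2O5/MeSO3H, as solvent), rt then 50 °C; ice–water
Reagents that add atoms: none
Why: Friedel–Crafts cycloacylation of a β-aryloxyacrylate, that is the second half of the Ruhemann chromone synthesis and the oxygen counterpart of the Gould–Jacobs quinolone closure, which is known to run on alkyl esters in Eaton's reagent. The acid first removes the aryl tert-butyl group by E1 loss of isobutene (10); O-protonation of the push–pull ester then gives the C2–C3 bond single-bond character, so both alkene isomers reach the geometry with aryloxy and ester groups cis. Loss of methanol gives a donor-stabilised acylium ion at C4, which is attacked by a ring-A carbon ortho to O1, and proton loss restores the arene. Ring C closes in the 6-exo-trig mode (the C4=O bond stays outside the new ring O1–C2–C3–C4–C4a–C8a), and no stereocentre is formed. The step needs no choice between the two ortho carbons: closure is expected, and drawn, at coumarin C8 (para to the free 5-OH and the usual site of attack in 7-oxygenated coumarins), but closure at coumarin C6 would serve equally, since steps 6 and 7 delete the lactone and restore the mirror plane through C6 and C8a. It does need ring A over ring B, which is secured because the ring-B carbon within reach is meta to its hydroxyl and would have to close a five-membered indenone, whereas the ring-A carbons are ortho or para to three oxygens. The coumarin lactone, the enol methyl ether and the free phenols should tolerate the anhydrous acid, as in Eaton-type xanthone syntheses from unprotected polyphenols.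

Step 6
Reactants: 11 5-hydroxy-8-(4-hydroxyphenyl)-9-methoxy-2H,10H-pyrano[2,3-f]chromene-2,10-dione
Product: 12 5-hydroxy-8-(4-hydroxyphenyl)-9-methoxy-3,4-dihydro-2H,10H-pyrano[2,3-f]chromene-2,10-dione
Conditions: H2 (3 atm), 10% Pd/C, THF–AcOH, 40 °C
Reagents that add atoms: none
Why: Catalytic hydrogenation of a coumarin to a 3,4-dihydrocoumarin; the cis-disubstituted lactone alkene should be reduced, while the tetrasubstituted, methoxy-bearing C2=C3 bond of the γ-pyrone, which routinely survives hydrogenolytic debenzylation of flavones, should stay. The non-nucleophilic solvent keeps the aryl lactone closed.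

Step 7
Reactants: 12 5-hydroxy-8-(4-hydroxyphenyl)-9-methoxy-3,4-dihydro-2H,10H-pyrano[2,3-f]chromene-2,10-dione
Product: 14 target, via methyl ketone 13 (not isolated)
Conditions: MeMgBr (8 equiv), THF, −10 °C to rt; sat. aq NH4Cl, 0 °C
Reagents that add atoms: methylmagnesium bromide, C[Mg]Br
Why: Double Grignard addition to a dihydrocoumarin, the classical route to 2-(3-hydroxy-3-methylbutyl)phenols. The first two equivalents form the 7- and 4'-phenoxides, both conjugated with C4=O, and ring opening frees the chelating 5-phenoxide, so the pyranone carbonyl is shut down while the aryl ester and then ketone 13 react. The buffered quench avoids chroman closure.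

## Compound list

1 | phloroglucinol | Oc1cc(O)cc(O)c1 | starting material
2 | ethyl propiolate | C#CC(=O)OCC | starting material
3 | 5,7-dihydroxycoumarin | O=c1ccc2c(O)cc(O)cc2o1 | intermediate
4 | 4-(tert-butoxy)benzaldehyde | CC(C)(C)Oc1ccc(C=O)cc1 | starting material
5 | methyl 2-(dimethoxyphosphoryl)-2-methoxyacetate | COC(=O)C(OC)P(=O)(OC)OC | starting material
6 | methyl 3-[4-(tert-butoxy)phenyl]-2-methoxyprop-2-enoate (E/Z mixture) | COC(=O)C(OC)=Cc1ccc(OC(C)(C)C)cc1 | intermediate
7 | methyl 2,3-dibromo-3-[4-(tert-butoxy)phenyl]-2-methoxypropanoate (racemic diastereomer mixture, not isolated) | COC(=O)C(Br)(OC)C(Br)c1ccc(OC(C)(C)C)cc1 | intermediate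
8 | methyl 3-bromo-3-[4-(tert-butoxy)phenyl]-2-methoxyprop-2-enoate (E/Z mixture) | COC(=O)C(OC)=C(Br)c1ccc(OC(C)(C)C)cc1 | intermediate
9 | methyl 3-[4-(tert-butoxy)phenyl]-3-[(5-hydroxy-2-oxo-2H-chromen-7-yl)oxy]-2-methoxyprop-2-enoate (E/Z mixture) | COC(=O)C(OC)=C(Oc1cc(O)c2ccc(=O)oc2c1)c1ccc(OC(C)(C)C)cc1 | intermediate
10 | methyl 3-[(5-hydroxy-2-oxo-2H-chromen-7-yl)oxy]-3-(4-hydroxyphenyl)-2-methoxyprop-2-enoate (not isolated) | COC(=O)C(OC)=C(Oc1cc(O)c2ccc(=O)oc2c1)c1ccc(O)cc1 | intermediate
11 | 5-hydroxy-8-(4-hydroxyphenyl)-9-methoxy-2H,10H-pyrano[2,3-f]chromene-2,10-dione | COc1c(-c2ccc(O)cc2)oc2cc(O)c3ccc(=O)oc3c2c1=O | intermediate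
12 | 5-hydroxy-8-(4-hydroxyphenyl)-9-methoxy-3,4-dihydro-2H,10H-pyrano[2,3-f]chromene-2,10-dione | COc1c(-c2ccc(O)cc2)oc2cc(O)c3c(OC(=O)CC3)c2c1=O | intermediate
13 | 5,7-dihydroxy-2-(4-hydroxyphenyl)-3-methoxy-6-(3-oxobutyl)-4H-chromen-4-one (not isolated) | COc1c(-c2ccc(O)cc2)oc2cc(O)c(CCC(C)=O)c(O)c2c1=O | intermediate
14 | 5,7-dihydroxy-6-(3-hydroxy-3-methylbutyl)-2-(4-hydroxyphenyl)-3-methoxy-4H-chromen-4-one | COc1c(-c2ccc(O)cc2)oc2cc(O)c(CCC(C)(C)O)c(O)c2c1=O | target

## Step count and least certain steps

Total steps: 7. Longest linear sequence: 6 (steps 2, 3, 4, 5, 6, 7, from 4). The other branch (step 1) joins at step 4.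

**Step 5 (key step).**
- Risks:
  - The acylium ion is strongly donor-stabilised, and ring A carries only one free hydroxyl beside two attenuated oxygens, so closure may be slow.
  - During a slow closure, adventitious water may cleave the aryl vinyl ether.
  - Ring B may recapture the tert-butyl cation.
  - The phenols may be sulfonylated.
- Fallback (known C-first chemistry, from 3 back to 12):
  - Friedel–Crafts acylation of 3 with methoxyacetyl chloride/AlCl3, which in 5,7-dihydroxycoumarins goes mainly to C8, would give 5,7-dihydroxy-8-(methoxyacetyl)coumarin F1. There the lactone oxygen occupies one ortho position of the ketone, so only one hydroxyl can close ring C.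
  - Aroylation with 4-(benzyloxy)benzoyl chloride would give the 5,7-bis[4-(benzyloxy)benzoate] F2.
  - Baker–Venkataraman transfer, cyclodehydration and hydrolysis of the remaining ester would give the 4'-O-benzyl ether of 11 F3.
  - Hydrogenation as in step 6 removes the benzyl group, saturates the lactone and returns to 12.

**Step 4.**
- Risks:
  - Addition of a delocalised, weakly nucleophilic phenoxide to a tetrasubstituted, donor-substituted acceptor may be sluggish.
  - The reaction may leak to the 5-oxygen or to both oxygens, because the discrimination rests on a modest acidity difference and on peri hindrance.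
- Fallback (from 8 back to 11):
  - 2,4,6-Trihydroxybenzaldehyde is used as the ring-A partner. Its two ortho hydroxyls are held in hydrogen bonds to the formyl group and its para hydroxyl is a vinylogous acid. With 8 it would give methyl 3-[4-(tert-butoxy)phenyl]-3-(4-formyl-3,5-dihydroxyphenoxy)-2-methoxyprop-2-enoate F4.
  - Wittig olefination with methyl (triphenylphosphoranylidene)acetate would give the (E)-cinnamate F5.
  - In Eaton's reagent F5 should isomerise through its protonated form, lactonise through either of its two equivalent hydroxyls and close ring C, returning at 11.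

**Step 3.**
- Risks:
  - The α-bromo-α-methoxy ester may collapse by loss of methyl bromide.
  - The alkoxyarene may be brominated.
  - Base may induce loss of bromine back to the alkene.
- Fallback (from 4 back to 9):
  - Aldol addition of the lithium enolate of methyl methoxyacetate to 4 would give the β-hydroxy ester F6.
  - Dess–Martin oxidation would give the β-keto ester F7.
  - NaH/PhNTf2 would give the enol triflate F8.
  - F8 takes the place of 8 towards 3 (addition–elimination or Pd-catalysed C–O coupling) and returns at 9.

**Step 7.**
- Risks:
  - The magnesium phenoxides may precipitate before the lactone has reacted.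
  - Enolisation of the intermediate ketone may stop the addition halfway.
  - The reagent may attack the pyranone at C4 or C2.
  - Traces of acid at work-up may close the chroman.
- Fallback (from 12 back to 14):
  - Aminolysis of the lactone with N,O-dimethylhydroxylamine/iPrMgCl would give the Weinreb amide F9.
  - One methyl addition would stop at 13, now isolated.
  - The non-basic, ketone-selective methyltitanium triisopropoxide would take 13 to 14.

**Step 6.**
- Risks:
  - Hydrogen uptake may stall because the flat tetracycle is poorly soluble.
  - The aryl lactone may undergo solvolysis.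
  - The C2=C3 bond may be slowly over-reduced.
- Fallback (from 1 back to 12, no hydrogenation):
  - 1 and acrylic acid over an acid resin would give 5,7-dihydroxychroman-2-one F10.
  - The conditions of step 4 with 8 would give the saturated aryl vinyl ether F11.
  - Eaton's reagent would close F11 directly to 12.
  - The price is that the O-selectivity then rests on steric factors alone.

## Further compounds

F1 | step 5 | 5,7-dihydroxy-8-(2-methoxyacetyl)-2H-chromen-2-one | COCC(=O)c1c(O)cc(O)c2ccc(=O)oc12
F2 | step 5 | 8-(2-methoxyacetyl)-2-oxo-2H-chromene-5,7-diyl bis[4-(benzyloxy)benzoate] | COCC(=O)c1c(OC(=O)c2ccc(OCc3ccccc3)cc2)cc(OC(=O)c2ccc(OCc3ccccc3)cc2)c2ccc(=O)oc12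
F3 | step 5 | 8-[4-(benzyloxy)phenyl]-5-hydroxy-9-methoxy-2H,10H-pyrano[2,3-f]chromene-2,10-dione | COc1c(-c2ccc(OCc3ccccc3)cc2)oc2cc(O)c3ccc(=O)oc3c2c1=O
F4 | step 4 | methyl 3-[4-(tert-butoxy)phenyl]-3-(4-formyl-3,5-dihydroxyphenoxy)-2-methoxyprop-2-enoate | COC(=O)C(OC)=C(Oc1cc(O)c(C=O)c(O)c1)c1ccc(OC(C)(C)C)cc1
F5 | step 4 | methyl (E)-3-{4-[1-(4-tert-butoxyphenyl)-2,3-dimethoxy-3-oxoprop-1-enyl]oxy-2,6-dihydroxyphenyl}prop-2-enoate | COC(=O)/C=C/c1c(O)cc(OC(=C(OC)C(=O)OC)c2ccc(OC(C)(C)C)cc2)cc1O
F6 | step 3 | methyl 3-[4-(tert-butoxy)phenyl]-3-hydroxy-2-methoxypropanoate (racemic diastereomer mixture) | COC(=O)C(OC)C(O)c1ccc(OC(C)(C)C)cc1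
F7 | step 3 | methyl 3-[4-(tert-butoxy)phenyl]-2-methoxy-3-oxopropanoate (racemic) | COC(=O)C(OC)C(=O)c1ccc(OC(C)(C)C)cc1
F8 | step 3 | methyl 3-[4-(tert-butoxy)phenyl]-2-methoxy-3-(trifluoromethylsulfonyloxy)prop-2-enoate | COC(=O)C(OC)=C(OS(=O)(=O)C(F)(F)F)c1ccc(OC(C)(C)C)cc1
F9 | step 7 | 3-[5,7-dihydroxy-2-(4-hydroxyphenyl)-3-methoxy-4-oxo-4H-chromen-6-yl]-N-methoxy-N-methylpropanamide | CON(C)C(=O)CCc1c(O)cc2oc(-c3ccc(O)cc3)c(OC)c(=O)c2c1O
F10 | step 6 | 5,7-dihydroxychroman-2-one | O=C1CCc2c(O)cc(O)cc2O1
F11 | step 6 | methyl 3-[4-(tert-butoxy)phenyl]-3-[(5-hydroxy-2-oxochroman-7-yl)oxy]-2-methoxyprop-2-enoate | COC(=O)C(OC)=C(Oc1cc(O)c2c(c1)OC(=O)CC2)c1ccc(OC(C)(C)C)cc1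
A1 | alternative 1 | 5,7-dihydroxy-2-(4-hydroxyphenyl)-3-methoxy-4H-chromen-4-one (kaempferol 3-methyl ether) | COc1c(-c2ccc(O)cc2)oc2cc(O)cc(O)c2c1=O
A2 | alternative 1 | 5,7-dihydroxy-2-(4-hydroxyphenyl)-3-methoxy-6-(3-methylbut-2-enyl)-4H-chromen-4-one | COc1c(-c2ccc(O)cc2)oc2cc(O)c(CC=C(C)C)c(O)c2c1=O
A3 | alternative 2 | 7-(benzyloxy)-2-[4-(benzyloxy)phenyl]-5-hydroxy-6-iodo-3-methoxy-4H-chromen-4-one | COc1c(-c2ccc(OCc3ccccc3)cc2)oc2cc(OCc3ccccc3)c(I)c(O)c2c1=O
A4 | alternative 2 | 7-(benzyloxy)-2-[4-(benzyloxy)phenyl]-5-hydroxy-6-[(E)-3-hydroxy-3-methylbut-1-enyl]-3-methoxy-4H-chromen-4-one | COc1c(-c2ccc(OCc3ccccc3)cc2)oc2cc(OCc3ccccc3)c(/C=C/C(C)(C)O)c(O)c2c1=O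
A5 | alternative 3 | 2-methoxy-1-[2,4,6-trihydroxy-3-(3-hydroxy-3-methylbutyl)phenyl]ethanone | COCC(=O)c1c(O)cc(O)c(CCC(C)(C)O)c1O
A6 | alternative 3 | 5,7-dihydroxy-8-(3-hydroxy-3-methylbutyl)-2-(4-hydroxyphenyl)-3-methoxy-4H-chromen-4-one | COc1c(-c2ccc(O)cc2)oc2c(CCC(C)(C)O)c(O)cc(O)c2c1=O
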